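The quinone ring is read as a folded tetraketide: oxygen on C2 and C4, methyl on C5, the docosyl chain on C6, and C1 (the carbonyl beside the chain) entering as a carboxyl carbon. Everything rests on cutting the ring bond C1–C6 of this six-membered carbocycle. In the forward sense, acyclic methyl 6-methyl-3,5,7-trioxononacosanoate closes by intramolecular aldol condensation of its ester-flanked methylene onto the chain ketone. Dehydration and enolisation then give the pentasubstituted resorcylate ring with every substituent in place in one operation. The ester carbon is later exchanged for oxygen (Dakin), and oxidative demethylation across C1/C4 furnishes the methoxyquinone.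

Key step: step 5

Remark: aromatic intermediates are named with the ring numbering of the target quinone (C1 = carbon that ends as the carbonyl beside the docosyl chain), not by lowest locants, so that each atom can be followed. The target has no stereocentre; the one stereocentre of the acyclic intermediates is racemic, enolisable and erased on aromatisation.

Remark: the dioxinone only fragments near 110 °C, so the acylketene is generated in toluene in a sealed vessel with methanol as the trap, not in boiling methanol.

Step 1
Reactants: 1 2,2,6-trimethyl-4H-1,3-dioxin-4-one; 2 propanoyl chloride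
Product: 4 2,2-dimethyl-6-(2-oxobutyl)-4H-1,3-dioxin-4-one, via lithium dienolate 3 (not isolated)
Conditions: LiN(SiMe3)2, THF, −78 °C; then 2 (dienolate in twofold excess), −78 °C; aq NH4Cl
Reagents that add atoms: none
Why: The extended lithium dienolate of the dioxinone is C-acylated at its γ-carbon by the acid chloride (vinylogous Claisen-type acylation), and the excess dienolate absorbs the acidic proton of the product so that 2 should be fully consumed.

Step 2
Reactants: 5 tricosanoic acid
Product: 7 N-methoxy-N-methyltricosanamide, via acyl imidazole 6 (not isolated)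
Conditions: 1,1'-carbonyldiimidazole, THF, 45 °C; then MeNH(OMe)·HCl, 45 °C
Reagents that add atoms: N,O-dimethylhydroxylamine hydrochloride, CNOC.Cl
Why: Activation of the acid as its imidazolide followed by aminolysis is a standard amide synthesis, and gentle warming keeps the waxy C23 acid in solution.

Step 3
Reactants: 4 2,2-dimethyl-6-(2-oxobutyl)-4H-1,3-dioxin-4-one; 7 N-methoxy-N-methyltricosanamide
Product: 9 2,2-dimethyl-6-(3-methyl-2,4-dioxohexacosyl)-4H-1,3-dioxin-4-one (racemic at the methyl-bearing carbon), via dilithium dianion 8 (not isolated)
Conditions: LiN(iPr)2 (2.1 equiv), THF, −78 °C; then 7 in THF, −78 to −10 °C; aq NH4Cl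
Reagents that add atoms: none
Why: Double deprotonation gives a 1,3-dicarbonyl-type dianion that reacts at its less stabilised terminus (the former ethyl CH2), and the N-methoxy-N-methyl amide transfers a single acyl group without over-addition (Claisen-type C-acylation), the new methyl-bearing centre forming racemic.

Step 4
Reactants: 9 2,2-dimethyl-6-(3-methyl-2,4-dioxohexacosyl)-4H-1,3-dioxin-4-one
Product: 11 methyl 6-methyl-3,5,7-trioxononacosanoate (racemic, mixture of keto and enol tautomers, used crude), via acylketene 10 (not isolated)
Conditions: MeOH (20 equiv), toluene, 110 °C, sealed tube; evaporate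
Reagents that add atoms: methanol, CO
Why: Thermal retro-[4+2] fragmentation of the dioxinone releases acetone and an acylketene that methanol traps as the β-keto ester, the large excess of methanol making intermolecular capture faster than capture by an internal enol oxygen.

Step 5
Reactants: 11 methyl 6-methyl-3,5,7-trioxononacosanoate
Product: 13 methyl 6-docosyl-2,4-dihydroxy-5-methylbenzoate, via cyclic aldol adduct 12 (not isolated)
Conditions: Cs2CO3, MeOH–THF, rt; then HCl in MeOH, rt
Reagents that add atoms: none
Why: Cs2CO3 deprotonates the most acidic site, the chain C2 methylene between the ester and the C3 ketone, and this enolate adds to the chain C7 ketone to form the ring bond C1–C6 of the target, giving the cyclic β-hydroxy diketone 12; acid then drives loss of water and enolisation of the two ring ketones to the aromatic resorcylate. The closest known reaction type is the biomimetic aldol cyclisation–aromatisation of 3,5,7-triketo esters to β-resorcylates. The carbocycle closes in a 6-(enolendo)-exo-trig mode. No stereocentre survives, since the carbinol and methyl-bearing centres of 12 form as a mixture and are both erased on aromatisation. The step needs chemoselectivity for C–C closure over lactonisation to a 4-hydroxy-2-pyrone, over γ-pyranone formation and over Claisen closure of chain C6 onto the ester; the oxygen closures are held back by forming the C–C bond under mild base before any acid is added, and the Claisen mode is blocked by the C6 methyl, which would end on a quaternary ring carbon that cannot aromatise. The other aldol mode, from the chain methylene C8 onto the C3 ketone, should not compete because C8 is not doubly activated.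

Step 6
Reactants: 13 methyl 6-docosyl-2,4-dihydroxy-5-methylbenzoate
Product: 14 methyl 6-docosyl-2,4-dimethoxy-5-methylbenzoate
Conditions: MeI (excess), K2CO3, DMF, 45 °C
Reagents that add atoms: iodomethane, CI
Why: Williamson O-methylation of both phenols, where excess MeI and warming overcome the hydrogen bond of the C2 hydroxyl to the ester and no differentiation of the two oxygens is needed.

Step 7
Reactants: 14 methyl 6-docosyl-2,4-dimethoxy-5-methylbenzoate
Product: 15 (6-docosyl-2,4-dimethoxy-5-methylphenyl)methanol
Conditions: LiAlH4, THF, 0 °C to reflux; then H2O, aq NaOH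
Reagents that add atoms: none
Why: Hydride reduction of the di-ortho-substituted benzoate to the benzylic alcohol, with hot THF overcoming the steric shielding and the aryl ethers inert.

Step 8
Reactants: 15 (6-docosyl-2,4-dimethoxy-5-methylphenyl)methanol
Product: 16 6-docosyl-2,4-dimethoxy-5-methylbenzaldehyde
Conditions: MnO2 (activated, excess), CH2Cl2, rt
Reagents that add atoms: none
Why: MnO2 oxidises the electron-rich benzylic alcohol selectively to the aldehyde and should not over-oxidise it.

Step 9
Reactants: 16 6-docosyl-2,4-dimethoxy-5-methylbenzaldehyde
Product: 18 6-docosyl-2,4-dimethoxy-5-methylphenol, via aryl formate 17 (not isolated)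
Conditions: mCPBA, CH2Cl2, 0 °C to rt; then K2CO3 (cat.), MeOH–THF, rt
Reagents that add atoms: 3-chloroperoxybenzoic acid, OOC(=O)c1cccc(Cl)c1
Why: Dakin oxidation in its Baeyer–Villiger form, in which the aryl group activated by ortho and para methoxy groups migrates in preference to hydride and mild methanolysis of the formate frees the C1 phenol.

Step 10
Reactants: 18 6-docosyl-2,4-dimethoxy-5-methylphenol
Product: 19 6-docosyl-2-methoxy-5-methyl-1,4-benzoquinone (2-docosyl-5-methoxy-3-methylcyclohexa-2,5-diene-1,4-dione)
Conditions: (NH4)2Ce(NO3)6 (2.2 equiv), MeCN–CH2Cl2–H2O, 0 °C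
Reagents that add atoms: water, O
Why: Two-electron oxidation of the para-methoxyphenol by tetravalent cerium gives a cation that water captures at C4, and loss of methanol delivers the para-quinone (oxidative demethylation), the C2 methoxy group staying because the para mode is favoured over the ortho mode.

Compound list
1 | 2,2,6-trimethyl-4H-1,3-dioxin-4-one | CC1=CC(=O)OC(C)(C)O1 | starting material
2 | propanoyl chloride | CCC(=O)Cl | starting material
3 | lithium dienolate of 1 (lithium 2,2-dimethyl-6-methylidene-6H-1,3-dioxin-4-olate) | [Li+].C=C1C=C([O-])OC(C)(C)O1 | intermediate (not isolated)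
4 | 2,2-dimethyl-6-(2-oxobutyl)-4H-1,3-dioxin-4-one | CCC(=O)CC1=CC(=O)OC(C)(C)O1 | intermediate
5 | tricosanoic acid | CCCCCCCCCCCCCCCCCCCCCCC(=O)O | starting material
6 | 1-(imidazol-1-yl)tricosan-1-one | CCCCCCCCCCCCCCCCCCCCCCC(=O)n1ccnc1 | intermediate (not isolated)
7 | N-methoxy-N-methyltricosanamide | CCCCCCCCCCCCCCCCCCCCCCC(=O)N(C)OC | intermediate
8 | dilithium dianion of 4 (deprotonated at the CH2 between ring and ketone and at the ethyl CH2) | [Li+].[Li+].CC=C([O-])C=C1C=C([O-])OC(C)(C)O1 | intermediate (not isolated)
9 | 2,2-dimethyl-6-(3-methyl-2,4-dioxohexacosyl)-4H-1,3-dioxin-4-one (racemic) | CCCCCCCCCCCCCCCCCCCCCCC(=O)C(C)C(=O)CC1=CC(=O)OC(C)(C)O1 | intermediate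
10 | 6-methyl-3,5,7-trioxononacos-1-en-1-one (acylketene, racemic) | CCCCCCCCCCCCCCCCCCCCCCC(=O)C(C)C(=O)CC(=O)C=C=O | intermediate (not isolated)
11 | methyl 6-methyl-3,5,7-trioxononacosanoate (racemic, enolisable) | CCCCCCCCCCCCCCCCCCCCCCC(=O)C(C)C(=O)CC(=O)CC(=O)OC | intermediate
12 | methyl 2-docosyl-2-hydroxy-3-methyl-4,6-dioxocyclohexane-1-carboxylate (mixture of stereoisomers) | COC(=O)C1C(=O)CC(=O)C(C)C1(O)CCCCCCCCCCCCCCCCCCCCCC | intermediate (not isolated)
13 | methyl 6-docosyl-2,4-dihydroxy-5-methylbenzoate | COC(=O)c1c(O)cc(O)c(C)c1CCCCCCCCCCCCCCCCCCCCCC | intermediate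
14 | methyl 6-docosyl-2,4-dimethoxy-5-methylbenzoate | COC(=O)c1c(OC)cc(OC)c(C)c1CCCCCCCCCCCCCCCCCCCCCC | intermediate
15 | (6-docosyl-2,4-dimethoxy-5-methylphenyl)methanol | OCc1c(OC)cc(OC)c(C)c1CCCCCCCCCCCCCCCCCCCCCC | intermediate
16 | 6-docosyl-2,4-dimethoxy-5-methylbenzaldehyde | O=Cc1c(OC)cc(OC)c(C)c1CCCCCCCCCCCCCCCCCCCCCC | intermediate
17 | 6-docosyl-2,4-dimethoxy-5-methylphenyl formate | O=COc1c(OC)cc(OC)c(C)c1CCCCCCCCCCCCCCCCCCCCCC | intermediate (not isolated)
18 | 6-docosyl-2,4-dimethoxy-5-methylphenol | Oc1c(OC)cc(OC)c(C)c1CCCCCCCCCCCCCCCCCCCCCC | intermediate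
19 | 6-docosyl-2-methoxy-5-methyl-1,4-benzoquinone | CCCCCCCCCCCCCCCCCCCCCCC1=C(C)C(=O)C=C(OC)C1=O | target

Total step count: 10. Longest linear sequence: 9 steps (steps 1 and 3–10 from dioxinone 1; the branch from tricosanoic acid 5, steps 2–10, is equally long).

Steps most likely to fail

Step 3. The acyl transfer to the secondary carbanion terminus of the dianion may stall because the waxy amide crystallises from THF at low temperature, or the dianion may be quenched by proton exchange, returning 4. The fallback sets out from 4 and 7 and comes back at 9, replacing acylation by aldol addition and oxidation. Amide 7 would be reduced with LiAlH4 in THF at 0 °C to tricosanal F1. Dianion 8, generated from 4 as before, should add to this more reactive electrophile at −78 °C to give 6-(4-hydroxy-3-methyl-2-oxohexacosyl)-2,2-dimethyl-4H-1,3-dioxin-4-one F2 as a diastereomer mixture, which is of no consequence. Oxidation of the secondary alcohol with the triacetoxy periodinane (DMP) in CH2Cl2 at rt should then give diketo-dioxinone 9.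

Step 5. Ring closure may go through oxygen instead of carbon (lactonisation onto the ester, or hemiketalisation onto the chain ketone followed by dehydration), or methoxide may cleave the 2-methyl-1,3-diketone in a retro-Claisen reaction. The fallback sets out from 9 and comes back at 13, moving the aromatisation ahead of the ring opening of the dioxinone. Treatment of 9 with Et3N in CH2Cl2 at rt over 4 Å molecular sieves should close the same C–C bond from the dioxinone α-carbon onto the chain ketone and give 5-docosyl-7-hydroxy-2,2,6-trimethyl-4H-1,3-benzodioxin-4-one F3. Here the carboxyl is locked in the acetonide and cannot lactonise. NaOMe in MeOH–THF at reflux would then open the benzodioxinone to resorcylate 13 with loss of acetone.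

Step 10. The oxidation may take the ortho path with loss of the C2 methyl group, the phenol may couple oxidatively, or the reaction may stall because the lipophilic substrate separates from the aqueous oxidant. The fallback sets out from 13 and comes back at 19; it installs the C1 oxygen by direct ring oxidation and so needs no demethylation.
- Saponification of 13 with KOH in aqueous ethylene glycol at reflux, then acidification and warming, should decarboxylate the β-resorcylic acid to 5-docosyl-4-methylbenzene-1,3-diol F4.
- Teuber oxidation with (KO3S)2NO in CH2Cl2–aqueous KH2PO4 with Bu4NHSO4 as phase-transfer agent should attack the only free position para to a hydroxyl (C1) and give 6-docosyl-2-hydroxy-5-methyl-1,4-benzoquinone F5.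
- O-Methylation of this vinylogous acid with Me2SO4 and K2CO3 in acetone should give 19.

Further compounds
F1 | step 3 | tricosanal | CCCCCCCCCCCCCCCCCCCCCCC=O
F2 | step 3 | 6-(4-hydroxy-3-methyl-2-oxohexacosyl)-2,2-dimethyl-4H-1,3-dioxin-4-one (mixture of diastereomers) | CCCCCCCCCCCCCCCCCCCCCCC(O)C(C)C(=O)CC1=CC(=O)OC(C)(C)O1
F3 | step 5 | 5-docosyl-7-hydroxy-2,2,6-trimethyl-4H-1,3-benzodioxin-4-one | CC1(C)OC(=O)c2c(O1)cc(O)c(C)c2CCCCCCCCCCCCCCCCCCCCCC
F4 | step 10 | 5-docosyl-4-methylbenzene-1,3-diol | Cc1c(O)cc(O)cc1CCCCCCCCCCCCCCCCCCCCCC
F5 | step 10 | 6-docosyl-2-hydroxy-5-methyl-1,4-benzoquinone | CCCCCCCCCCCCCCCCCCCCCCC1=C(C)C(=O)C=C(O)C1=O
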